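The north-east run cannot be levelling off for want of material: at 54.5% target, 45.5% of the substrate, the limiting reagent, still stands beside reagent charged at 3 equiv. So the step runs back. I take the crystals to hold c(released group) fixed, which leaves one quantity for a flask at rest: Q, c(target) over c(substrate) times c(reagent).

| setting | south-west | north-east | teal | red | blue |
|---|---|---|---|---|---|
| substrate | 0.54 M | 0.54 M | 0.80 M | 0.80 M | 0.80 M |
| reagent | 3 equiv | 3 equiv | 3.00 equiv | 3.00 equiv | 3.00 equiv |
| temperature | 39 °C | 47 °C | 50 °C | 35 °C |  |
| remark | run made earlier | run made earlier |  |  | at 35 °C until 4.0 min, from then on at 50 °C |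
| time |  |  | 20 min | 20 min | 20 min |

- south-west (time / min: target / %): 2.50: 16.2; 4.00: 23.0; 6.00: 31.1; 10.0: 41.3; 15.0: 49.1; 20.0: 53.9; 30.0: 58.8
- north-east (time / min: target / %): 1.50: 18.7; 2.50: 27.2; 4.00: 35.5; 6.00: 42.7; 8.00: 46.5; 12.0: 51.2; 20.0: 54.5

(readings scatter by 0.3 percentage points)

- the best flask by amount of target, in percent of the substrate charged; "all alike" if 1.5 percentage points covers them all (teal / red / blue / all alike)
- amount of target at the end, in percent of the substrate charged, teal
- amount of target at the end, in percent of the substrate charged, red
- amount of target at the end, in percent of the substrate charged, blue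

- amounts and yields of released group count crystals too
- given per volume of solution although it is solid: crystals
- steps thought possible: substrate + reagent <-> target + released group; crystals <-> released group

I work with what is left, the fraction of substrate and the equivalents of reagent, and read Q two ways. The first way treats the last reading as rest. The second balances rates. The first reading of each run, counted as forward step, gives a forward constant: 0.0449 M⁻¹ min⁻¹ at 39 °C and 0.0881 M⁻¹ min⁻¹ at 47 °C. The slope between the last two readings is then forward rate minus back rate, and the back rate gives Q. At 47 °C the ways agree, 0.904 M⁻¹ against 0.907 M⁻¹, so I trust that number. At 39 °C they part, 1.10 M⁻¹ against 1.21 M⁻¹, and the first way cheats: the south-west run still climbs from 53.9% to 58.8% over its last interval, which is no rest.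

Taking ln Q and ln k as straight in temperature, 0.814 M⁻¹ is the plateau quotient at 50 °C, the value of c(target) over c(substrate) times c(reagent) at which a flask with crystals stands still, and Q at 35 °C is 1.40 M⁻¹. Solved for these charges, they give plateaus of 60.9% and 71.9%.

But a plateau takes time. I reckon an approach time, after which the distance still to go is down by a factor e: the reciprocal of forward constant times charged substrate times the separation of the two roots of the balance. It is 2.55 min at 50 °C and 11.3 min at 35 °C. Teal has 7.83 such times and blue 6.27 after its change, so I put both at 60.9%. Red has 1.77, so its plateau number cheats and I expect 59.7%.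

The forecast, made from the same runs, says all alike, with teal 61.6%, red 61.3% and blue 61.5%, on the suggestion that “the released group crystallises early and stays at saturation”. It stands 0.7 percentage points above my teal and 1.6 points above my red.

The flasks end at 60.6% for teal, 59.9% for red and 60.4% for blue: all alike.

    substrate + reagent ⇌ target + released group (K = 0.199, k = 0.0306 M⁻¹ min⁻¹, Ea = 75.0 kJ mol⁻¹, ΔH = −31.0 kJ mol⁻¹)
    crystals ⇌ released group, rate k2*(cs2 - [released group]) while solid is left; crystals form when [released group] > cs2 (solubility = 0.140 M, k = 1.19 min⁻¹)
    (constants at 35 °C)

Teal stops short because of the reverse step: without it, teal gives 98.5% in place of 60.6%. The end state of teal, with c(released group) at 0.140 M, gives a quotient of 0.804 M⁻¹ against my 0.814 M⁻¹. For the flask like blue but with 1.20 equiv of reagent, 0.814 M⁻¹ gives a plateau of 35.5%, and that flask holds 34.9% target.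

(The data were computed from invented constants.)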